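**Retrosynthetic overview**
- The A-ring prenyl group and the free 5-OH are unveiled together in the last step: a 5-O-prenyl ether on the finished (2S)-flavanone is moved to C8 by a Eu(III) para-Claisen–Cope shift.
- The flavanone C ring comes from a 2'-hydroxychalcone by a catalytic enantioselective 6-endo oxa-Michael closure (chalcone-isomerase-type step, sets C2 = S). The O-prenyl group leaves only one A-ring phenol free, so closure has one regiochemical outcome.
- The chalcone comes from a Claisen–Schmidt union of an O-prenylated phloroacetophenone methyl ether and a chromene salicylaldehyde, with no protecting groups.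
- The dimethylpyran ring comes from DDQ oxidation of an ortho-prenylphenol (o-quinone methide, then oxa-6π closure; prenyl-cyclase-type step), after C5-prenylation of 2,4-dihydroxybenzaldehyde.
- Ring order: pyran ring first (step 3), then the flavanone C ring (step 5); both benzene rings are bought.

Assumption: 2',6'-dihydroxy-4'-methoxyacetophenone is bought as a catalogue compound, and the target is the 2S enantiomer, as the given SMILES encodes.

**Step 1**
Reactants: 1 2',6'-dihydroxy-4'-methoxyacetophenone; 2 prenyl bromide (1-bromo-3-methylbut-2-ene)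
Product: 3 1-[2-hydroxy-4-methoxy-6-(3-methylbut-2-enyloxy)phenyl]ethanone
Conditions: 2 (1.05 equiv), K2CO3 (1.2 equiv), acetone, reflux, 6 h
Reagents that add atoms: none
Why: Williamson ether synthesis on one of two equivalent phenols; the remaining OH stays locked in the hydrogen bond to the ketone and resists a second alkylation, and the ether installed is both the mask for the future 5-OH and the latent C8 prenyl group.

**Step 2**
Reactants: 4 2,4-dihydroxybenzaldehyde; 5 2-methylbut-3-en-2-ol
Product: 6 2,4-dihydroxy-5-(3-methylbut-2-enyl)benzaldehyde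
Conditions: 5 (1.2 equiv), BF3·OEt2 (0.3 equiv), dioxane, rt, 12 h; chromatography to remove the 3-prenyl isomer
Reagents that add atoms: none
Why: Friedel–Crafts prenylation (the chemical counterpart of an aromatic prenyltransferase): the dimethylallyl cation attacks through its primary terminus at C5, which is para to the 2-OH, ortho to the 4-OH and less hindered than the doubly flanked C3.

**Step 3**
Reactants: 6 2,4-dihydroxy-5-(3-methylbut-2-enyl)benzaldehyde
Product: 8 7-hydroxy-2,2-dimethyl-2H-chromene-6-carbaldehyde, via o-quinone methide 7 (not isolated)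
Conditions: DDQ (1.1 equiv), toluene, 80 °C, 1 h
Reagents that add atoms: none
Why: DDQ dehydrogenative cyclisation: hydride abstraction from the benzylic/allylic CH2 gives o-quinone methide 7, whose oxa-6π electrocyclisation closes the 2,2-dimethylpyran onto the 4-OH, the only hydroxyl ortho to the prenyl group, so only the linear chromene can form.

**Step 4**
Reactants: 3 1-[2-hydroxy-4-methoxy-6-(3-methylbut-2-enyloxy)phenyl]ethanone; 8 7-hydroxy-2,2-dimethyl-2H-chromene-6-carbaldehyde
Product: 10 (E)-3-(7-hydroxy-2,2-dimethyl-2H-chromen-6-yl)-1-[2-hydroxy-4-methoxy-6-(3-methylbut-2-enyloxy)phenyl]prop-2-en-1-one, via aldol adduct 9 (not isolated)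
Conditions: KOH (50% aq, 10 equiv), EtOH, 0 °C to rt, 36 h, dark; then cold 1 M HCl to pH 5
Reagents that add atoms: none
Why: Claisen–Schmidt aldol condensation, which tolerates both free phenols as phenoxides; E1cB loss of water from aldol 9 gives the E-enone, and in strong base the chalcone dianion does not ring-close, so the chalcone is isolated on cold acidification.

**Step 5**
Reactants: 10 (E)-3-(7-hydroxy-2,2-dimethyl-2H-chromen-6-yl)-1-[2-hydroxy-4-methoxy-6-(3-methylbut-2-enyloxy)phenyl]prop-2-en-1-one
Product: 11 (2S)-2-(7-hydroxy-2,2-dimethyl-2H-chromen-6-yl)-7-methoxy-5-(3-methylbut-2-enyloxy)chroman-4-one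
Conditions: epi-9-amino-9-deoxyquinidine N-[3,5-bis(trifluoromethyl)phenyl]thiourea (10 mol%), toluene, 0 °C to rt, 48 h, dark
Reagents that add atoms: none
Why: Proposed new method: the quinuclidine nitrogen deprotonates the only free A-ring phenol (the other is the prenyl ether, so only the 5-O-prenyl-7-methoxy regioisomer can form) while the thiourea N–H pair binds the enone carbonyl, so the ion-paired phenoxide adds 6-endo-trig to one face of Cβ and sets C2 as S under catalyst control (checked by CD, 2S flavanones showing a positive Cotton effect near 330 nm and a negative one near 290 nm; the quinine-derived pseudoenantiomer is used if the sense is reversed), the 6'-alkoxy group twisting the chalcone so that closure is downhill; the closest known chemistry is the cinchona-thiourea intramolecular oxa-Michael closure of α-carboalkoxy-activated 2'-hydroxychalcones and the cinchona-alkaloid isomerisation of simple 2'-hydroxychalcones, which so far gives only moderate ee.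

**Step 6**
Reactants: 11 (2S)-2-(7-hydroxy-2,2-dimethyl-2H-chromen-6-yl)-7-methoxy-5-(3-methylbut-2-enyloxy)chroman-4-one
Product: 14 maackiaflavanone A, (2S)-5-hydroxy-2-(7-hydroxy-2,2-dimethyl-2H-chromen-6-yl)-7-methoxy-8-(3-methylbut-2-enyl)chroman-4-one, via ortho-dienone 12 (not isolated), via para-dienone 13 (not isolated)
Conditions: Eu(fod)3 (10 mol%), PhCl, 85 °C, 12 h
Reagents that add atoms: none
Why: Eu(III)-catalysed aromatic Claisen–Cope (para-Claisen) rearrangement: chelation of Eu between C4=O and the 5-O-prenyl oxygen triggers the [3,3] shift to C6 (12), a Cope [3,3] shift carries the group on to C8 as a normal prenyl (13) and enolisation gives the hydrogen-bonded 5-OH, all under neutral conditions that leave the C2 stereocentre, the 2'-OH and the chromene untouched.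

**Compound list**
1 | 2',6'-dihydroxy-4'-methoxyacetophenone | CC(=O)c1c(O)cc(OC)cc1O | starting material
2 | prenyl bromide (1-bromo-3-methylbut-2-ene) | CC(C)=CCBr | starting material
3 | 1-[2-hydroxy-4-methoxy-6-(3-methylbut-2-enyloxy)phenyl]ethanone | CC(=O)c1c(O)cc(OC)cc1OCC=C(C)C | intermediate
4 | 2,4-dihydroxybenzaldehyde | O=Cc1ccc(O)cc1O | starting material
5 | 2-methylbut-3-en-2-ol | CC(C)(O)C=C | starting material
6 | 2,4-dihydroxy-5-(3-methylbut-2-enyl)benzaldehyde | O=Cc1cc(CC=C(C)C)c(O)cc1O | intermediate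
7 | o-quinone methide, 6-hydroxy-3-(3-methylbut-2-enylidene)-4-oxocyclohexa-1,5-diene-1-carbaldehyde | O=CC1=CC(=CC=C(C)C)C(=O)C=C1O | intermediate (not isolated)
8 | 7-hydroxy-2,2-dimethyl-2H-chromene-6-carbaldehyde | O=Cc1cc2C=CC(C)(C)Oc2cc1O | intermediate
9 | aldol adduct, racemic 3-hydroxy-3-(7-hydroxy-2,2-dimethyl-2H-chromen-6-yl)-1-[2-hydroxy-4-methoxy-6-(3-methylbut-2-enyloxy)phenyl]propan-1-one | O=C(CC(O)c1cc2C=CC(C)(C)Oc2cc1O)c1c(O)cc(OC)cc1OCC=C(C)C | intermediate (not isolated)
10 | (E)-3-(7-hydroxy-2,2-dimethyl-2H-chromen-6-yl)-1-[2-hydroxy-4-methoxy-6-(3-methylbut-2-enyloxy)phenyl]prop-2-en-1-one | O=C(/C=C/c1cc2C=CC(C)(C)Oc2cc1O)c1c(O)cc(OC)cc1OCC=C(C)C | intermediate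
11 | (2S)-2-(7-hydroxy-2,2-dimethyl-2H-chromen-6-yl)-7-methoxy-5-(3-methylbut-2-enyloxy)chroman-4-one | COc1cc(OCC=C(C)C)c2c(c1)O[C@H](c1cc3c(cc1O)OC(C)(C)C=C3)CC2=O | intermediate
12 | ortho-dienone, (2S)-2-(7-hydroxy-2,2-dimethyl-2H-chromen-6-yl)-7-methoxy-6-(2-methylbut-3-en-2-yl)-2,3-dihydrochromene-4,5(6H)-dione, C6 epimers | COC1=CC2=C(C(=O)C1C(C)(C)C=C)C(=O)C[C@@H](c1cc3c(cc1O)OC(C)(C)C=C3)O2 | intermediate (not isolated)
13 | para-dienone, (2S)-2-(7-hydroxy-2,2-dimethyl-2H-chromen-6-yl)-7-methoxy-8-(3-methylbut-2-enyl)-2,3-dihydrochromene-4,5(8H)-dione, C8 epimers | COC1=CC(=O)C2=C(C1CC=C(C)C)O[C@H](c1cc3c(cc1O)OC(C)(C)C=C3)CC2=O | intermediate (not isolated)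
14 | maackiaflavanone A, (2S)-5-hydroxy-2-(7-hydroxy-2,2-dimethyl-2H-chromen-6-yl)-7-methoxy-8-(3-methylbut-2-enyl)chroman-4-one | COc1cc(O)c2c(c1CC=C(C)C)O[C@H](c1cc3c(cc1O)OC(C)(C)C=C3)CC2=O | target

**Step count**
Total: 6 steps. Longest linear sequence: 5 steps (4 → 6 → 8 → 10 → 11 → 14; steps 2 to 6).

**Three steps most likely to fail, with fallbacks**

Step 5 (enantioselective ring closure). The electron-rich B ring makes the enone a weak acceptor and the free B-ring phenol may disturb catalyst binding, so the ee may be modest. 2-Hydroxychalcones also photoisomerise and close to hemiketals, hence the dark. The fallback sets out from 10 and replaces catalyst control by resolution. NaOAc in refluxing EtOH closes 10 to the racemic flavanone, racemic 2-(7-hydroxy-2,2-dimethyl-2H-chromen-6-yl)-7-methoxy-5-(3-methylbut-2-enyloxy)chroman-4-one F1. Kinetic resolution by asymmetric transfer hydrogenation (RuCl(p-cymene)[(R,R)-TsDPEN], HCO2H/Et3N, rt, about 50% conversion) follows. By the usual aryl-ketone model this catalyst delivers hydride to give the 4R alcohol, so it should consume the 2R ketone as the cis alcohol (2R,4R)-2-(7-hydroxy-2,2-dimethyl-2H-chromen-6-yl)-7-methoxy-5-(3-methylbut-2-enyloxy)chroman-4-ol F2. The unreacted 2S ketone is separated by chromatography, and the route is rejoined at 11.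

Step 6 (Claisen–Cope). Dienone 12 may enolise before the Cope shift and give the 6-(1,1-dimethylallyl) isomer. Heating a flavanone with a free 2'-OH may also erode ee through reversible opening at C2. The fallback sets out from 1 and 2 and puts the prenyl group on carbon before the ring is made.
- C-Prenylation of 1 with 2 in 10% aq KOH (0 °C to rt) gives 1-[2,6-dihydroxy-4-methoxy-3-(3-methylbut-2-enyl)phenyl]ethanone F3.
- MOMCl (1.05 equiv) and K2CO3 in acetone protect the less hindered phenol, the one not flanked by the prenyl group, to give 1-[2-hydroxy-4-methoxy-6-(methoxymethoxy)-3-(3-methylbut-2-enyl)phenyl]ethanone F4.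
- Claisen–Schmidt condensation with 8 (KOH, EtOH) gives (E)-3-(7-hydroxy-2,2-dimethyl-2H-chromen-6-yl)-1-[2-hydroxy-4-methoxy-6-(methoxymethoxy)-3-(3-methylbut-2-enyl)phenyl]prop-2-en-1-one F5.
- The thiourea-catalysed oxa-Michael closure of step 5, now through the only free, prenyl-flanked phenol, gives (2S)-2-(7-hydroxy-2,2-dimethyl-2H-chromen-6-yl)-7-methoxy-5-(methoxymethoxy)-8-(3-methylbut-2-enyl)chroman-4-one F6.
- HCl (cat.) in MeOH at rt removes the MOM group, and the route is rejoined at 14.

Step 2 (C5-prenylation). The 3-prenyl isomer, diprenylation and acid-induced chroman formation will keep the yield low. The fallback sets out from 4 and fixes the position by halogenation. Br2 in AcOH at rt brominates para to the 2-OH to give 5-bromo-2,4-dihydroxybenzaldehyde F7. A linear-selective Pd-catalysed Suzuki–Miyaura coupling with prenylboronic acid pinacol ester (Pd/biarylphosphine, K3PO4, aq MeCN, 70 °C) then gives the prenyl arene, and the route is rejoined at 6.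

**Further compounds**
F1 | step 5 | racemic 2-(7-hydroxy-2,2-dimethyl-2H-chromen-6-yl)-7-methoxy-5-(3-methylbut-2-enyloxy)chroman-4-one | COc1cc(OCC=C(C)C)c2c(c1)OC(c1cc3c(cc1O)OC(C)(C)C=C3)CC2=O
F2 | step 5 | (2R,4R)-2-(7-hydroxy-2,2-dimethyl-2H-chromen-6-yl)-7-methoxy-5-(3-methylbut-2-enyloxy)chroman-4-ol | COc1cc(OCC=C(C)C)c2c(c1)O[C@@H](c1cc3c(cc1O)OC(C)(C)C=C3)C[C@H]2O
F3 | step 6 | 1-[2,6-dihydroxy-4-methoxy-3-(3-methylbut-2-enyl)phenyl]ethanone | CC(=O)c1c(O)cc(OC)c(CC=C(C)C)c1O
F4 | step 6 | 1-[2-hydroxy-4-methoxy-6-(methoxymethoxy)-3-(3-methylbut-2-enyl)phenyl]ethanone | CC(=O)c1c(OCOC)cc(OC)c(CC=C(C)C)c1O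
F5 | step 6 | (E)-3-(7-hydroxy-2,2-dimethyl-2H-chromen-6-yl)-1-[2-hydroxy-4-methoxy-6-(methoxymethoxy)-3-(3-methylbut-2-enyl)phenyl]prop-2-en-1-one | O=C(/C=C/c1cc2C=CC(C)(C)Oc2cc1O)c1c(OCOC)cc(OC)c(CC=C(C)C)c1O
F6 | step 6 | (2S)-2-(7-hydroxy-2,2-dimethyl-2H-chromen-6-yl)-7-methoxy-5-(methoxymethoxy)-8-(3-methylbut-2-enyl)chroman-4-one | COCOc1cc(OC)c(CC=C(C)C)c2c1C(=O)C[C@@H](c1cc3c(cc1O)OC(C)(C)C=C3)O2
F7 | step 2 | 5-bromo-2,4-dihydroxybenzaldehyde | O=Cc1cc(Br)c(O)cc1O
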